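**Plan**

- Retrosynthetic cuts: first C1–H/C2–H (hydrogenation) and C1–aryl (Suzuki coupling on the C1 enol triflate of a 1-tetralone); then C6–O and C7–O back to C–B; then C4a–C8a, C5–C6 and C7–C8 together in one cobalt [2+2+2] step; last the ketone–ethynyl, C2–CH2OMe and C3–propargyl bonds of the open chain.
- Enabling feature: ring A (C4a, C5, C6, C7, C8, C8a) is a benzene with H at C5 and C8 and O at C6 and C7, fused through C4a–C8a to ring B (C1–C4). This is the imprint of two terminal alkynes on a four-carbon tether plus one symmetric alkyne that supplies C6 and C7.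
- Forward order: the chain carrying both alkynes is built linearly from a succinate half-ester; rings A and B close together; boron is exchanged for OMe; the aryl group is attached at C1; the C1=C2 bond is hydrogenated.
- Stereochemistry: C3 (R) comes from alkylation on (R)-4-benzyl-2-oxazolidinone. C2 is carried as epimers and flattened in the enol triflate. C1 and C2 are set together by syn hydrogenation on the face anti to the C3 substituent, which gives the all-cis (1S,2S,3R) target.

Key step: step 9

Assumption: the centre α to the carbonyl (C2 of the hexynoates, C4 of the diyne, C2 of the tetralones) is carried as both epimers and drawn without a descriptor, because step 12 makes it sp2 and step 14 sets it anew; tetralin locants C1–C8a are used for the ring system throughout.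

**Route**

Step 1
Reactants: 1 4-tert-butoxy-4-oxobutanoic acid; 2 (R)-4-benzyl-2-oxazolidinone
Product: 4 tert-butyl 4-[(4R)-4-benzyl-2-oxo-1,3-oxazolidin-3-yl]-4-oxobutanoate, via mixed pivalic anhydride 3 (not isolated)
Conditions: t-BuCOCl, Et3N, THF, −20 °C; then 2, LiCl, −20 °C → rt
Reagents that add atoms: none
Why: Mixed-anhydride N-acylation, in which the oxazolidinone activated by LiCl/Et3N attacks the unhindered succinyl carbonyl of 3, a standard strong-base-free way to N-acyl oxazolidinones.

Step 2
Reactants: 4 tert-butyl 4-[(4R)-4-benzyl-2-oxo-1,3-oxazolidin-3-yl]-4-oxobutanoate; 5 3-bromo-1-(trimethylsilyl)prop-1-yne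
Product: 7 tert-butyl (3R)-3-{[(4R)-4-benzyl-2-oxo-1,3-oxazolidin-3-yl]carbonyl}-6-(trimethylsilyl)hex-5-ynoate, via sodium enolate 6 (not isolated)
Conditions: NaN(SiMe3)2, THF, −78 °C; then 5, −78 → −40 °C
Reagents that add atoms: none
Why: Evans asymmetric alkylation, in which the chelated (Z)-enolate forms only at the more acidic imide α-carbon and the benzyl group of the (R)-auxiliary blocks one face, so the propargylic bromide enters from the other and sets the future C3 as (R); the silyl cap removes the acidic alkyne C–H ahead of the strong-base step 5.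

Step 3
Reactants: 7 tert-butyl (3R)-3-{[(4R)-4-benzyl-2-oxo-1,3-oxazolidin-3-yl]carbonyl}-6-(trimethylsilyl)hex-5-ynoate
Product: 8 tert-butyl (3R)-3-(hydroxymethyl)-6-(trimethylsilyl)hex-5-ynoate
Conditions: LiBH4, MeOH (1 equiv), Et2O, 0 °C; aq. NH4Cl work-up
Reagents that add atoms: none
Why: Reductive cleavage of the N-acyl oxazolidinone, in which LiBH4 reduces the exocyclic imide carbonyl to the primary alcohol, leaves the hindered tert-butyl ester alone at 0 °C and returns the auxiliary without touching the stereocentre.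

Step 4
Reactants: 8 tert-butyl (3R)-3-(hydroxymethyl)-6-(trimethylsilyl)hex-5-ynoate
Product: 9 tert-butyl (3R)-3-(methoxymethyl)-6-(trimethylsilyl)hex-5-ynoate
Conditions: Me3OBF4, 1,8-bis(dimethylamino)naphthalene, 4 Å MS, CH2Cl2, 0 °C → rt
Reagents that add atoms: trimethyloxonium tetrafluoroborate, C[O+](C)C.F[B-](F)(F)F
Why: O-Methylation with a trimethyloxonium salt and a hindered amine base proceeds without an alkoxide, which under Williamson conditions would lactonise onto the γ-ester.

Step 5
Reactants: 9 tert-butyl (3R)-3-(methoxymethyl)-6-(trimethylsilyl)hex-5-ynoate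
Product: 11 tert-butyl (3R)-2,3-bis(methoxymethyl)-6-(trimethylsilyl)hex-5-ynoate (C2 epimers), via lithium enolate 10 (not isolated)
Conditions: LiN(iPr)2, THF, −78 °C; then MeOCH2Cl, −78 → −20 °C
Reagents that add atoms: chloromethyl methyl ether, COCCl
Why: Ester enolate alkylation, in which the preformed lithium enolate is C-alkylated by the very reactive α-chloro ether; the new C2 centre is not controlled, which is harmless because it becomes sp2 in step 12, and C3 is not acidic.

Step 6
Reactants: 11 tert-butyl (3R)-2,3-bis(methoxymethyl)-6-(trimethylsilyl)hex-5-ynoate (C2 epimers)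
Product: 12 tert-butyl (3R)-2,3-bis(methoxymethyl)hex-5-ynoate (C2 epimers)
Conditions: K2CO3 (0.3 equiv), MeOH, rt
Reagents that add atoms: none
Why: Base-catalysed methanolysis of the C(sp)–Si bond (protodesilylation) frees the terminal alkyne under conditions too mild to affect the tert-butyl ester or the ethers.

Step 7
Reactants: 12 tert-butyl (3R)-2,3-bis(methoxymethyl)hex-5-ynoate (C2 epimers)
Product: 14 (3R)-N-methoxy-2,3-bis(methoxymethyl)-N-methylhex-5-ynamide (C2 epimers), via carboxylic acid 13 (not isolated)
Conditions: CF3CO2H/CH2Cl2 (1:3), rt; evaporate; then MeNHOMe·HCl, EDC·HCl, HOBt (cat.), iPr2NEt, CH2Cl2, 0 °C → rt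
Reagents that add atoms: N,O-dimethylhydroxylamine hydrochloride, CNOC.Cl
Why: Acidolysis of the tert-butyl ester with loss of isobutene followed by carbodiimide amide coupling gives the Weinreb amide, and neither stage touches C3.

Step 8
Reactants: 14 (3R)-N-methoxy-2,3-bis(methoxymethyl)-N-methylhex-5-ynamide (C2 epimers); 15 ethynylmagnesium bromide
Product: 17 (5R)-4,5-bis(methoxymethyl)octa-1,7-diyn-3-one (C4 epimers), via magnesium hemiaminal 16 (not isolated)
Conditions: 15 (0.5 M in THF, 3.5 equiv), THF, 0 °C → rt; poured into cold 1 M HCl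
Reagents that add atoms: none
Why: Weinreb ketone synthesis, in which the chelated adduct 16 holds until the quench so only one ethynyl group is delivered, and the inverse acidic quench protonates the released N,O-dimethylhydroxylamine before it can add to the ynone.

Step 9
Reactants: 17 (5R)-4,5-bis(methoxymethyl)octa-1,7-diyn-3-one (C4 epimers); 18 1,2-bis(4,4,5,5-tetramethyl-1,3,2-dioxaborolan-2-yl)ethyne
Product: 19 (3R)-2,3-bis(methoxymethyl)-6,7-bis(4,4,5,5-tetramethyl-1,3,2-dioxaborolan-2-yl)-3,4-dihydronaphthalen-1(2H)-one (C2 epimers)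
Conditions: CpCo(CO)2 (Cp = C5H5, 20 mol %), 18 (4 equiv), degassed toluene, reflux, visible-light irradiation; 17 added by syringe pump over 8 h
Reagents that add atoms: none
Why: Loss of CO from CpCo(CO)2 under heat and light frees monovalent cobalt, which binds both alkynes of 17 and couples them oxidatively to a cobaltacyclopentadiene of trivalent cobalt; this forms C4a–C8a and so closes ring B as a six-membered carbocycle fused to the metallacycle. Alkyne 18 then coordinates and inserts (or adds across the metallacyclic diene in a [4+2] sense), and reductive elimination forms C5–C6 and C7–C8, closing ring A as the benzene ring and returning monovalent cobalt. The closest known reaction type is the cobalt-mediated [2+2+2] cocyclisation of 1,7-diynes with bis(trimethylsilyl)ethyne or alkynylboronates to 6,7-difunctionalised tetralins, and conjugated ynones are established partners in metal-catalysed alkyne cyclotrimerisation. No stereocentre is created: C3 is not acidic and passes through unchanged, and C2 is already an epimer mixture. The step needs chemoselectivity for cross- over homo-trimerisation, secured by slow addition of 17 into an excess of the bulky 18, which is reluctant to trimerise with itself; the symmetry of 18 and of ring A about the C6–C7 bond removes any regiochemical question.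

Step 10
Reactants: 19 (3R)-2,3-bis(methoxymethyl)-6,7-bis(4,4,5,5-tetramethyl-1,3,2-dioxaborolan-2-yl)-3,4-dihydronaphthalen-1(2H)-one (C2 epimers)
Product: 20 (3R)-6,7-dihydroxy-2,3-bis(methoxymethyl)-3,4-dihydronaphthalen-1(2H)-one (C2 epimers)
Conditions: NaBO3·4H2O (2.5 equiv), THF/H2O (1:1), 0 °C → rt; aq. Na2S2O3 then NH4Cl work-up
Reagents that add atoms: sodium perborate tetrahydrate (peroxoborate drawn without water of crystallisation), [Na+].[Na+].O[B-]1(O)OO[B-](O)(O)OO1
Why: Oxidation of the aryl C–B bonds by peroxoborate (1,2-shift of aryl from boron to oxygen, then hydrolysis) gives both phenols at the carbons that bore boron, and limited oxidant at low temperature keeps the slower Dakin-type oxidation of the aryl ketone from competing.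

Step 11
Reactants: 20 (3R)-6,7-dihydroxy-2,3-bis(methoxymethyl)-3,4-dihydronaphthalen-1(2H)-one (C2 epimers)
Product: 21 (3R)-6,7-dimethoxy-2,3-bis(methoxymethyl)-3,4-dihydronaphthalen-1(2H)-one (C2 epimers)
Conditions: MeI (3 equiv), K2CO3 (3 equiv), acetone, rt, under argon
Reagents that add atoms: iodomethane, CI
Why: Williamson etherification of the two phenoxides with a carbonate base that barely enolises the ketone at room temperature, so the β-methoxy ketone survives; any epimerisation at C2 is immaterial and C3 is not acidic.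

Step 12
Reactants: 21 (3R)-6,7-dimethoxy-2,3-bis(methoxymethyl)-3,4-dihydronaphthalen-1(2H)-one (C2 epimers)
Product: 23 (3R)-6,7-dimethoxy-2,3-bis(methoxymethyl)-3,4-dihydronaphthalen-1-yl trifluoromethanesulfonate, via potassium enolate 22 (not isolated)
Conditions: KN(SiMe3)2, THF, −78 °C; then N-(5-chloropyridin-2-yl)bis(trifluoromethanesulfonimide), −78 °C
Reagents that add atoms: N-(5-chloropyridin-2-yl)bis(trifluoromethanesulfonimide), FC(F)(F)S(=O)(=O)N(c1ccc(Cl)cn1)S(=O)(=O)C(F)(F)F
Why: Enol triflate formation, in which C2 carries the only enolisable hydrogen so a single enolate forms and is O-sulfonylated at −78 °C by the reactive pyridyl triflimide before it can expel methoxide; the C2 stereocentre is thereby removed.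

Step 13
Reactants: 23 (3R)-6,7-dimethoxy-2,3-bis(methoxymethyl)-3,4-dihydronaphthalen-1-yl trifluoromethanesulfonate; 24 (3,4-dimethoxyphenyl)boronic acid
Product: 25 (3R)-1-(3,4-dimethoxyphenyl)-6,7-dimethoxy-2,3-bis(methoxymethyl)-3,4-dihydronaphthalene
Conditions: Pd(PPh3)4 (5 mol %), 2 M aq. Na2CO3, DME, 80 °C
Reagents that add atoms: none
Why: Suzuki–Miyaura coupling, in which zerovalent palladium inserts into the vinyl C–OTf bond, the carbonate-activated boronate transmetalates and reductive elimination forms the C1–aryl bond without touching C3.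

Step 14
Reactants: 25 (3R)-1-(3,4-dimethoxyphenyl)-6,7-dimethoxy-2,3-bis(methoxymethyl)-3,4-dihydronaphthalene
Product: 26 (1S,2S,3R)-1-(3,4-dimethoxyphenyl)-6,7-dimethoxy-2,3-bis(methoxymethyl)-1,2,3,4-tetrahydronaphthalene
Conditions: H2 (4 atm), Pd/C (10 wt % Pd), EtOAc, rt
Reagents that add atoms: none
Why: Heterogeneous syn hydrogenation, in which the C3 methoxymethyl group sits pseudoaxial to escape A(1,2) strain with the C2 substituent and shields its face, so both hydrogens should add to C1 and C2 from the opposite face, placing the aryl group and both methoxymethyl groups cis and giving (1S,2S,3R); neutral ethyl acetate limits hydrogenolysis of the allylic C–O bond.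

**Compound list**

1 | 4-tert-butoxy-4-oxobutanoic acid | CC(C)(C)OC(=O)CCC(=O)O | starting material
2 | (R)-4-benzyl-2-oxazolidinone | O=C1N[C@H](Cc2ccccc2)CO1 | starting material
3 | 4-tert-butoxy-4-oxobutanoic pivalic anhydride | CC(C)(C)OC(=O)CCC(=O)OC(=O)C(C)(C)C | intermediate (not isolated)
4 | tert-butyl 4-[(4R)-4-benzyl-2-oxo-1,3-oxazolidin-3-yl]-4-oxobutanoate | CC(C)(C)OC(=O)CCC(=O)N1[C@H](Cc2ccccc2)COC1=O | intermediate
5 | 3-bromo-1-(trimethylsilyl)prop-1-yne | C[Si](C)(C)C#CCBr | starting material
6 | sodium (Z)-enolate of 4 | [Na+].[O-]/C(=C\CC(=O)OC(C)(C)C)N1[C@H](Cc2ccccc2)COC1=O | intermediate (not isolated)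
7 | tert-butyl (3R)-3-{[(4R)-4-benzyl-2-oxo-1,3-oxazolidin-3-yl]carbonyl}-6-(trimethylsilyl)hex-5-ynoate | O=C(N1[C@H](Cc2ccccc2)COC1=O)[C@@H](CC(=O)OC(C)(C)C)CC#C[Si](C)(C)C | intermediate
8 | tert-butyl (3R)-3-(hydroxymethyl)-6-(trimethylsilyl)hex-5-ynoate | OC[C@@H](CC(=O)OC(C)(C)C)CC#C[Si](C)(C)C | intermediate
9 | tert-butyl (3R)-3-(methoxymethyl)-6-(trimethylsilyl)hex-5-ynoate | COC[C@@H](CC(=O)OC(C)(C)C)CC#C[Si](C)(C)C | intermediate
10 | lithium enolate of 9 | [Li+].COC[C@@H](C=C([O-])OC(C)(C)C)CC#C[Si](C)(C)C | intermediate (not isolated)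
11 | tert-butyl (3R)-2,3-bis(methoxymethyl)-6-(trimethylsilyl)hex-5-ynoate, C2 epimers | COC[C@@H](C(COC)C(=O)OC(C)(C)C)CC#C[Si](C)(C)C | intermediate
12 | tert-butyl (3R)-2,3-bis(methoxymethyl)hex-5-ynoate, C2 epimers | COC[C@@H](C(COC)C(=O)OC(C)(C)C)CC#C | intermediate
13 | (3R)-2,3-bis(methoxymethyl)hex-5-ynoic acid, C2 epimers | COC[C@@H](C(COC)C(=O)O)CC#C | intermediate (not isolated)
14 | (3R)-N-methoxy-2,3-bis(methoxymethyl)-N-methylhex-5-ynamide, C2 epimers | COC[C@@H](C(COC)C(=O)N(C)OC)CC#C | intermediate
15 | ethynylmagnesium bromide | C#C[Mg]Br | starting material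
16 | bromomagnesium (5R)-3-[methoxy(methyl)amino]-4,5-bis(methoxymethyl)octa-1,7-diyn-3-olate (drawn with both alkyne C–H bonds intact) | COC[C@@H](C(COC)C(O[Mg]Br)(C#C)N(C)OC)CC#C | intermediate (not isolated)
17 | (5R)-4,5-bis(methoxymethyl)octa-1,7-diyn-3-one, C4 epimers | COC[C@@H](C(COC)C(=O)C#C)CC#C | intermediate (key-step precursor)
18 | 1,2-bis(4,4,5,5-tetramethyl-1,3,2-dioxaborolan-2-yl)ethyne | CC1(C)OB(OC1(C)C)C#CB1OC(C)(C)C(C)(C)O1 | starting material
19 | (3R)-2,3-bis(methoxymethyl)-6,7-bis(4,4,5,5-tetramethyl-1,3,2-dioxaborolan-2-yl)-3,4-dihydronaphthalen-1(2H)-one, C2 epimers | COC[C@@H]1Cc2cc(B3OC(C)(C)C(C)(C)O3)c(B3OC(C)(C)C(C)(C)O3)cc2C(=O)C1COC | intermediate (key-step product)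
20 | (3R)-6,7-dihydroxy-2,3-bis(methoxymethyl)-3,4-dihydronaphthalen-1(2H)-one, C2 epimers | COC[C@@H]1Cc2cc(O)c(O)cc2C(=O)C1COC | intermediate
21 | (3R)-6,7-dimethoxy-2,3-bis(methoxymethyl)-3,4-dihydronaphthalen-1(2H)-one, C2 epimers | COC[C@@H]1Cc2cc(OC)c(OC)cc2C(=O)C1COC | intermediate
22 | potassium enolate of 21 | [K+].COC[C@@H]1Cc2cc(OC)c(OC)cc2C([O-])=C1COC | intermediate (not isolated)
23 | (3R)-6,7-dimethoxy-2,3-bis(methoxymethyl)-3,4-dihydronaphthalen-1-yl trifluoromethanesulfonate | COC[C@@H]1Cc2cc(OC)c(OC)cc2C(OS(=O)(=O)C(F)(F)F)=C1COC | intermediate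
24 | (3,4-dimethoxyphenyl)boronic acid | COc1ccc(B(O)O)cc1OC | starting material
25 | (3R)-1-(3,4-dimethoxyphenyl)-6,7-dimethoxy-2,3-bis(methoxymethyl)-3,4-dihydronaphthalene | COC[C@@H]1Cc2cc(OC)c(OC)cc2C(c2ccc(OC)c(OC)c2)=C1COC | intermediate
26 | (1S,2S,3R)-1-(3,4-dimethoxyphenyl)-6,7-dimethoxy-2,3-bis(methoxymethyl)-1,2,3,4-tetrahydronaphthalene | COC[C@@H]1Cc2cc(OC)c(OC)cc2[C@H](c2ccc(OC)c(OC)c2)[C@@H]1COC | target

**Step count and risks**

Total step count: 14. Longest linear sequence: 14 steps (1 and 2 to 26); the route is fully linear, with 5, 15, 18 and 24 bought.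

Most likely to fail, in order:

Risk 1, step 9. The conjugated terminal ynone may oligomerise or tie up the cobalt as an unreactive complex, so that cross-trimerisation stalls or the diyne trimerises with itself. The fallback takes the carbonyl out of conjugation before the cobalt step and restores it afterwards. It sets out from 17, which is reduced with NaBH4/CeCl3·7H2O in MeOH at −78 °C to (5R)-4,5-bis(methoxymethyl)octa-1,7-diyn-3-ol F1. Silylation with t-BuMe2SiCl and imidazole in DMF gives tert-butyl{[(5R)-4,5-bis(methoxymethyl)octa-1,7-diyn-3-yl]oxy}dimethylsilane F2, a non-conjugated 1,7-diyne of the classical kind. Cocyclisation with 18 under the conditions of step 9 should give tert-butyl{[(3R)-2,3-bis(methoxymethyl)-6,7-bis(4,4,5,5-tetramethyl-1,3,2-dioxaborolan-2-yl)-1,2,3,4-tetrahydronaphthalen-1-yl]oxy}dimethylsilane F3. NaBO3·4H2O oxidation then gives (3R)-1-[tert-butyl(dimethyl)silyloxy]-2,3-bis(methoxymethyl)-1,2,3,4-tetrahydronaphthalene-6,7-diol F4, and MeI/K2CO3 gives tert-butyl{[(3R)-6,7-dimethoxy-2,3-bis(methoxymethyl)-1,2,3,4-tetrahydronaphthalen-1-yl]oxy}dimethylsilane F5. Bu4NF in THF frees (3R)-6,7-dimethoxy-2,3-bis(methoxymethyl)-1,2,3,4-tetrahydronaphthalen-1-ol F6, and MnO2 in CH2Cl2 oxidises this benzylic alcohol to the ketone, coming back to the route at 21. With no ketone present during the perborate and methylation steps, the detour also avoids Dakin-type oxidation and base-induced loss of methanol there.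

Risk 2, step 12. Enolate 22 may lose methoxide by E1cB elimination before it is trapped, giving the exocyclic enone and, through double-bond migration, a naphthol with loss of C3. The fallback avoids the enolate altogether and sets out from 21. Addition of the organocerium reagent made from (3,4-dimethoxyphenyl)magnesium bromide and anhydrous CeCl3 in THF at −78 °C, which adds to hindered enolisable ketones with little deprotonation, gives (3R)-1-(3,4-dimethoxyphenyl)-6,7-dimethoxy-2,3-bis(methoxymethyl)-1,2,3,4-tetrahydronaphthalen-1-ol F7. Dehydration of this doubly benzylic carbinol with catalytic p-TsOH in toluene at rt can only occur toward C2, the sole β-carbon bearing hydrogen, and comes back to the route at 25, bypassing 23.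

Risk 3, step 14. Hydrogen may add to both faces of the tetrasubstituted alkene, or the allylic C–O bond at C2 may be cleaved on the palladium surface before the hindered alkene is saturated. The fallback moves stereocontrol from the substrate to a homogeneous chiral catalyst and sets out from 25. It uses [Ir(cod)(L)][B(C6H3(CF3)2)4] (cod = cycloocta-1,5-diene; L = 4-tert-butyl-2-[2-(diphenylphosphanyl)phenyl]-4,5-dihydro-1,3-oxazole, in the enantiomeric form that delivers hydrogen to the face anti to the C3 substituent), H2 (50 bar), CH2Cl2, rt. Cationic iridium complexes of this ligand class reduce tetrasubstituted aryl alkenes by syn addition under catalyst control and do not hydrogenolyse allylic ethers. The fallback arrives directly at 26 and makes no new compound.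

Further compounds
F1 | step 9 | (5R)-4,5-bis(methoxymethyl)octa-1,7-diyn-3-ol (C3 and C4 epimers) | COC[C@@H](C(COC)C(O)C#C)CC#C
F2 | step 9 | tert-butyl{[(5R)-4,5-bis(methoxymethyl)octa-1,7-diyn-3-yl]oxy}dimethylsilane (C3 and C4 epimers) | COC[C@@H](C(COC)C(O[Si](C)(C)C(C)(C)C)C#C)CC#C
F3 | step 9 | tert-butyl{[(3R)-2,3-bis(methoxymethyl)-6,7-bis(4,4,5,5-tetramethyl-1,3,2-dioxaborolan-2-yl)-1,2,3,4-tetrahydronaphthalen-1-yl]oxy}dimethylsilane (C1 and C2 epimers) | COC[C@@H]1Cc2cc(B3OC(C)(C)C(C)(C)O3)c(B3OC(C)(C)C(C)(C)O3)cc2C(O[Si](C)(C)C(C)(C)C)C1COC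
F4 | step 9 | (3R)-1-[tert-butyl(dimethyl)silyloxy]-2,3-bis(methoxymethyl)-1,2,3,4-tetrahydronaphthalene-6,7-diol (C1 and C2 epimers) | COC[C@@H]1Cc2cc(O)c(O)cc2C(O[Si](C)(C)C(C)(C)C)C1COC
F5 | step 9 | tert-butyl{[(3R)-6,7-dimethoxy-2,3-bis(methoxymethyl)-1,2,3,4-tetrahydronaphthalen-1-yl]oxy}dimethylsilane (C1 and C2 epimers) | COC[C@@H]1Cc2cc(OC)c(OC)cc2C(O[Si](C)(C)C(C)(C)C)C1COC
F6 | step 9 | (3R)-6,7-dimethoxy-2,3-bis(methoxymethyl)-1,2,3,4-tetrahydronaphthalen-1-ol (C1 and C2 epimers) | COC[C@@H]1Cc2cc(OC)c(OC)cc2C(O)C1COC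
F7 | step 12 | (3R)-1-(3,4-dimethoxyphenyl)-6,7-dimethoxy-2,3-bis(methoxymethyl)-1,2,3,4-tetrahydronaphthalen-1-ol (C1 and C2 epimers) | COC[C@@H]1Cc2cc(OC)c(OC)cc2C(O)(c2ccc(OC)c(OC)c2)C1COC
F0 | step 14 | none | none
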